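The benzene ring of the target is built, not bought. Its para pattern, with C1 carrying the acyloxyethyl tether and C4 the hydroxyl, is cut into a four-carbon piece (C2, C1, C6, C5) and a two-carbon piece (C3, C4). A cobalt-catalysed formal [4+2] union of a 2-substituted buta-1,3-diene that already holds the complete hexacosanoate tether with ethynylboronic acid pinacol ester makes C2–C3 and C4–C5 in one operation and closes the carbocycle as a 1,4-cyclohexadiene, with boron at C4 as a masked hydroxyl. The diene ester is reached by ethylene–alkyne metathesis of but-3-ynyl hexacosanoate; dehydrogenation and C–B oxidation complete the route.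

Key step: step 3

Remark: the para orientation of the terminal ethynylboronate on the diphosphine cobalt catalyst is assumed by analogy with other terminal alkynes; it is the one point the plan must confirm. The target and all intermediates are achiral, so no stereocentre or double-bond geometry has to be set.

Step 1
Reactants: 1 hexacosanoic acid; 2 but-3-yn-1-ol
Product: 3 but-3-yn-1-yl hexacosanoate
Conditions: DCC, DMAP (cat.), CH2Cl2/THF (1:1), 0 °C to rt
Reagents that add atoms: none
Why: Steglich esterification, in which the carbodiimide activates the fatty acid and DMAP relays the acyl group to the unhindered primary alcohol, while the terminal alkyne is inert.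

Step 2
Reactants: 3 but-3-yn-1-yl hexacosanoate; 4 ethylene
Product: 5 3-methylenepent-4-en-1-yl hexacosanoate
Conditions: second-generation Grubbs catalyst (5 mol%), C2H4 (1 atm), toluene, 60 °C
Reagents that add atoms: none
Why: Ethylene–alkyne cross-enyne metathesis, in which the ruthenium methylidene should add to the terminal alkyne to give a vinylcarbene that ethylene turns over, converting the C≡C unit into a 2-substituted buta-1,3-diene; homopropargylic esters are established substrates and the saturated ester chain is inert.

Step 3
Reactants: 5 3-methylenepent-4-en-1-yl hexacosanoate; 6 2-ethynyl-4,4,5,5-tetramethyl-1,3,2-dioxaborolane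
Product: 7 2-[4-(4,4,5,5-tetramethyl-1,3,2-dioxaborolan-2-yl)cyclohexa-1,4-dien-1-yl]ethyl hexacosanoate
Conditions: CoBr2(dppe) (10 mol%), Zn powder (20 mol%), ZnI2 (20 mol%), CH2Cl2, rt, slow addition of 6
Reagents that add atoms: none
Why: Zinc should reduce CoBr2(dppe) to monovalent cobalt and ZnI2 should remove bromide, so that a cationic diphosphine cobalt centre binds the s-cis diene of 5 together with alkyne 6; oxidative cyclisation then forms the first C–C bond in a trivalent cobaltacycle (σ-vinyl, η3-allyl) and reductive elimination forms the second and frees the catalyst. The closest known reaction type is the cobalt-catalysed neutral Diels–Alder reaction of unactivated alkynes, alkynylboronic esters among them, with 2-substituted buta-1,3-dienes. The single new ring, a six-membered carbocycle, closes by intermolecular [4+2] annulation in which the diene carbons C2, C1, C6, C5 and the alkyne carbons C3, C4 are joined through C2–C3 and C4–C5; no stereocentre is created, so nothing has to be controlled there. The selectivity needed is para (1,4) over meta (1,3) orientation, that is, bonding of the boron-bearing carbon C4 to the diene terminus C5 remote from the tether, which the chelating diphosphine is expected to impose as it does for other terminal alkynes and which keeps the bulky boronate away from the substituted diene carbon C1. Slow addition of 6 should hold back alkyne cyclotrimerisation, and the neutral medium at room temperature should leave the ester, the C–B bond and the skipped diene untouched, where a thermal cycloaddition of these unactivated partners would not proceed.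

Step 4
Reactants: 7 2-[4-(4,4,5,5-tetramethyl-1,3,2-dioxaborolan-2-yl)cyclohexa-1,4-dien-1-yl]ethyl hexacosanoate
Product: 8 2-[4-(4,4,5,5-tetramethyl-1,3,2-dioxaborolan-2-yl)phenyl]ethyl hexacosanoate
Conditions: DDQ (1.1 equiv), toluene, rt
Reagents that add atoms: none
Why: Quinone dehydrogenation, in which DDQ abstracts hydride from one doubly allylic CH2 and the resulting arenium ion loses a proton from the other CH2, so the ring aromatises without touching the C–B bond or the ester.

Step 5
Reactants: 8 2-[4-(4,4,5,5-tetramethyl-1,3,2-dioxaborolan-2-yl)phenyl]ethyl hexacosanoate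
Product: 9 2-(4-hydroxyphenyl)ethyl hexacosanoate
Conditions: NaBO3·4H2O (3 equiv), THF/H2O (1:1), rt
Reagents that add atoms: sodium perborate, NaBO3 (used as the tetrahydrate), SMILES [Na+].[O-]OB=O
Why: Oxidative ipso-hydroxylation of an arylboronic ester, in which the peroxide oxygen adds to boron, the aryl group shifts from boron to oxygen at the same ring carbon and the borate is hydrolysed to the phenol; the weakly basic perborate medium should spare the primary fatty ester.

Compound list
1 | hexacosanoic acid | CCCCCCCCCCCCCCCCCCCCCCCCCC(=O)O | starting material
2 | but-3-yn-1-ol | C#CCCO | starting material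
3 | but-3-yn-1-yl hexacosanoate | CCCCCCCCCCCCCCCCCCCCCCCCCC(=O)OCCC#C | intermediate
4 | ethylene | C=C | starting material
5 | 3-methylenepent-4-en-1-yl hexacosanoate | CCCCCCCCCCCCCCCCCCCCCCCCCC(=O)OCCC(=C)C=C | intermediate
6 | 2-ethynyl-4,4,5,5-tetramethyl-1,3,2-dioxaborolane (ethynylboronic acid pinacol ester) | C#CB1OC(C)(C)C(C)(C)O1 | starting material
7 | 2-[4-(4,4,5,5-tetramethyl-1,3,2-dioxaborolan-2-yl)cyclohexa-1,4-dien-1-yl]ethyl hexacosanoate | CCCCCCCCCCCCCCCCCCCCCCCCCC(=O)OCCC1=CCC(B2OC(C)(C)C(C)(C)O2)=CC1 | intermediate
8 | 2-[4-(4,4,5,5-tetramethyl-1,3,2-dioxaborolan-2-yl)phenyl]ethyl hexacosanoate | CCCCCCCCCCCCCCCCCCCCCCCCCC(=O)OCCc1ccc(B2OC(C)(C)C(C)(C)O2)cc1 | intermediate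
9 | 2-(4-hydroxyphenyl)ethyl hexacosanoate | CCCCCCCCCCCCCCCCCCCCCCCCCC(=O)OCCc1ccc(O)cc1 | target

Total step count: 5. Longest linear sequence: 5 steps (1 → 3 → 5 → 7 → 8 → 9).

Steps most likely to fail

1. Step 3 (cobalt [4+2]).
- Risk: the alkyne may enter the cobaltacycle with the opposite orientation, so that boron ends meta to the tether, or the terminal alkyne may trimerise faster than it cross-reacts.
- Fallback: it sets out from diene ester 5 and changes the placeholder at C4 from boron to silicon. Diene 5 is combined under the same CoBr2(dppe)/Zn/ZnI2 system with ethynyltrimethylsilane, a bulky terminal alkyne of the class known to orient para with diphosphine cobalt catalysts and slow to trimerise. This should give 2-[4-(trimethylsilyl)cyclohexa-1,4-dien-1-yl]ethyl hexacosanoate F1. DDQ in toluene should aromatise it to 2-[4-(trimethylsilyl)phenyl]ethyl hexacosanoate F2. ipso-Iododesilylation with ICl in CH2Cl2 at 0 °C should give 2-(4-iodophenyl)ethyl hexacosanoate F3. Miyaura borylation (B2pin2, Pd(dppf)Cl2, KOAc, dioxane, 80 °C) then returns to aryl boronate 8.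

2. Step 2 (ethylene–alkyne metathesis).
- Risk: the terminal alkyne may oligomerise on ruthenium, or the vinylcarbene may stall when ethylene is too dilute, leaving the alkyne unconverted.
- Fallback: it sets out from hexacosanoic acid 1 and builds the diene before the ester. Isoprene is potassiated at its methyl group with LiTMP/KOtBu in THF at −78 °C to (2-methylenebut-3-en-1-yl)potassium F4. Trapping with paraformaldehyde and aqueous quench should give 3-methylenepent-4-en-1-ol F5. Steglich esterification of this alcohol with acid 1 (DCC, DMAP, CH2Cl2/THF) rejoins the route at diene ester 5.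

3. Step 5 (C–B oxidation).
- Risk: saponification of the fatty ester in the basic peroxide medium may compete with a slow two-phase aryl migration of the waxy boronate.
- Fallback: it sets out from aryl boronate 8 and drives the competing cleavage to completion. H2O2/NaOH in THF/H2O at 50 °C, followed by acidification, should oxidise the C–B bond and cleave the ester, giving 4-(2-hydroxyethyl)phenol F6 together with recovered hexacosanoic acid 1. Immobilised Candida antarctica lipase B (toluene, 60 °C, 4 Å molecular sieves) should then acylate only the primary alcohol of the phenol-alcohol with acid 1, which returns to target 9.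

Further compounds
F1 | step 3 | 2-[4-(trimethylsilyl)cyclohexa-1,4-dien-1-yl]ethyl hexacosanoate | CCCCCCCCCCCCCCCCCCCCCCCCCC(=O)OCCC1=CCC([Si](C)(C)C)=CC1
F2 | step 3 | 2-[4-(trimethylsilyl)phenyl]ethyl hexacosanoate | CCCCCCCCCCCCCCCCCCCCCCCCCC(=O)OCCc1ccc([Si](C)(C)C)cc1
F3 | step 3 | 2-(4-iodophenyl)ethyl hexacosanoate | CCCCCCCCCCCCCCCCCCCCCCCCCC(=O)OCCc1ccc(I)cc1
F4 | step 2 | (2-methylenebut-3-en-1-yl)potassium | [K+].[CH2-]C(=C)C=C
F5 | step 2 | 3-methylenepent-4-en-1-ol | OCCC(=C)C=C
F6 | step 5 | 4-(2-hydroxyethyl)phenol | OCCc1ccc(O)cc1
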